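Late in these three runs the readings stop moving beyond their scatter, so I read the end of each table.

| flask | left-handed substrate | right-handed substrate | coupling partner | free catalyst | remark | time |
|---|---|---|---|---|---|---|
| oak | 20 mM | 20 mM | 10 mM | 40 µM | run made earlier |  |
| alder | 20 mM | 20 mM | 40 mM | 40 µM | run made earlier |  |
| elm | 20 mM | 20 mM | 20 mM | 20 µM | run made earlier |  |
| flask | 20 mM | 20 mM | 20.0 mM | 40 µM |  | 10 h |

| run | time / h | left-handed substrate / % | right-handed substrate / % | left-handed product / % |
|---|---|---|---|---|
| oak | 0.833 | 36.5 | 43.2 | 12.8 |
| oak | 2.50 | 35.7 | 43.4 | 14.4 |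
| oak | 4.00 | 34.7 | 43.1 | 14.4 |
| oak | 6.00 | 34.9 | 43.8 | 14.7 |
| oak | 10.0 | 35.3 | 42.6 | 13.8 |
| oak | 12.0 | 35.5 | 42.7 | 14.9 |
| alder | 1.00 | 12.3 | 26.9 | 38.8 |
| alder | 1.50 | 10.5 | 25.5 | 38.6 |
| alder | 2.50 | 10.1 | 25.7 | 40.0 |
| alder | 4.00 | 9.9 | 23.5 | 41.0 |
| alder | 8.00 | 9.8 | 24.4 | 40.2 |
| alder | 12.0 | 9.8 | 25.6 | 40.5 |
| elm | 1.00 | 28.8 | 39.7 | 21.0 |
| elm | 3.00 | 26.6 | 38.1 | 22.8 |
| elm | 6.00 | 26.1 | 38.1 | 24.1 |
| elm | 8.00 | 26.3 | 38.5 | 23.9 |
| elm | 12.0 | 26.1 | 36.9 | 23.3 |

(scatter of a reading: 0.5 percentage points)

* part of the left-handed substrate and right-handed substrate charged together that has reacted at 10 h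
* excess of left-handed product over right-handed product in the product at 10 h
* excess of right-handed substrate over left-handed substrate among what is left of the two at 10 h

- free catalyst is single-handed; left-handed substrate and right-handed substrate are mirror images of each other, charged as a racemate, each of them at the stated concentration
- the numbers in the tables scatter with a standard deviation of 0.5 percentage points
- an excess is below zero if the other one leads

I set oak beside alder, since both hold 40 µM of free catalyst, as the flask does. Elm has 20 µM, so I leave it out. I average the rows from 6.00 h in oak and from 4.00 h in alder. Right-handed substrate keeps 86.1% of its charge in oak and 49.0% in alder. Left-handed substrate keeps 70.5% and 19.7%.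

Now the balance of coupling partner, the limiting reagent of the flask, with 20.0 mM against 40.0 mM of substrates. What is left of c(coupling partner) is the charge minus what has reacted. That leaves 1.31 mM in oak and 13.7 mM in alder. Alder stands still with partner and both substrates present, so I take it that its catalyst has stopped working.

I call the logarithm of charge over remainder of right-handed substrate the progress. It reads 0.150 in oak and 0.713 in alder. From these two readings I get 0.0188 mM⁻¹, the final progress gained per mM of coupling partner charged at this catalyst charge. The alder logarithms of left-handed over right-handed read as a selectivity factor of 2.28.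

On a straight line between oak and alder, the flask reaches 0.338. Right-handed substrate then keeps 71.3% and left-handed keeps 46.3%. So I reckon c 41.2%, eP 30.3% and eS 21.3%.

The forecast, noting that “The runs stall well before the partner is used up”, gives 38.8%, 32% and 20.3%, close to mine but not the same.

The flask gives 40.1%, 31.1% and 20.8%. At 5.00 h the flask holds 0.113% of the catalyst charged as free catalyst, with 19.9% of its coupling partner charge still there. At 10.0 h its right-handed substrate keeps 72% of its charge, a progress of 0.323 against the 0.338 from my line.

    coupling partner + free catalyst + left-handed substrate → free catalyst + left-handed product (k = 2100 L² mol⁻² s⁻¹)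
    free catalyst → spent catalyst B (k = 2.20 × 10⁻⁴ s⁻¹)
    coupling partner + free catalyst + right-handed substrate → free catalyst + right-handed product (k = 910 L² mol⁻² s⁻¹)
    2 free catalyst → spent catalyst C (k = 30.0 L mol⁻¹ s⁻¹)
    coupling partner + free catalyst → spent catalyst A (k = 0.00570 L mol⁻¹ s⁻¹)

The neighbour with 50 mM of coupling partner lies beyond alder, and the same rise carries progress to 0.901. That leaves 40.6% of right-handed and 12.8% of left-handed substrate, so I reckon c at 73.3%. Computed, that neighbour gives 73.6%, with 40% of right-handed and 12% of left-handed substrate left.

The data were generated by integration with constants of no real substance, noise included.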